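A direct plan would build an open-chain alkyne–vinylcyclopropane A1 and close both rings at once by a rhodium-catalysed (5+2) cycloaddition to the bicyclo[5.3.0]decadiene A2, then oxidise the two alkenes in turn. Numbering: C1 is the methyl-bearing fusion carbon, C2–C4 the cyclopentane carbons, C5 the fusion CH, C6–C10 the cycloheptane carbons. Its weakest steps would be:
(a) the cycloaddition, which would have to form quaternary C1 at a fully substituted alkene terminus with face control from one silyloxy group;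
(b) the move of the C9=C10 alkene of A2 to a C8=C9 allylic alcohol by selenide opening of an epoxide and selenoxide elimination, three operations that would add no complexity;
(c) the late hydroboration of the hindered C5=C6 alkene of A3 with excess borane beside an epoxide and two acetates, which would have to set C5 and C6.

The new route cuts C1–C5 and C1–C10: C1 enters as a carbene carbon and C5–C10 as the ring of a 4-methyl-2-silyloxyphenyl group, so the arene brings the C8 methyl and the C6 oxygen. One intramolecular Buchner reaction of epoxy diazo ketone 12 closes the cyclopentanone, expands the benzene ring to the cycloheptatriene and sets quaternary C1 from C4. The triene is then resolved by its own polarity (enol ether to C6 ketone, γ,δ-epoxidation, one-step SmI2 shift to the C8=C9/C10–OH array), and the C4 hydroxyl delivers hydride to C2 and C6. The hindered cycloaddition, the three-step alkene transposition and the late hydroboration all disappear.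

Key step: step 7

Remark: the numbers C1–C10 are kept for the same carbons in all precursors; β is the face of the C1 methyl, α the opposite face; Ar = 4-methyl-2-[tri(propan-2-yl)silyloxy]phenyl.

Step 1
Reactants: 1 3-methylphenol (m-cresol); 2 ethyl 4-methyl-3-oxopentanoate
Product: 3 7-methyl-4-(propan-2-yl)-2H-chromen-2-one
Conditions: conc. H2SO4, 0 °C → rt
Reagents that add atoms: none
Why: Pechmann condensation (transesterification, ring closure para to the methyl group, dehydration) gives the coumarin, whose lactone ring holds the aryl group and the future C2 carbon cis on the C3=C4 double bond and places the future C6 oxygen and C8 methyl on the arene.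

Step 2
Reactants: 3 7-methyl-4-(propan-2-yl)-2H-chromen-2-one
Product: 4 2-[(2Z)-1-hydroxy-4-methylpent-2-en-3-yl]-5-methylphenol
Conditions: LiAlH4, Et2O, 0 °C; aq. potassium sodium tartrate
Reagents that add atoms: none
Why: Hydride reduction of the lactone (two 1,2-additions at the acyl carbon) releases the phenol and the primary allylic alcohol without touching the trisubstituted alkene, so the Z geometry imposed by the ring is kept.

Step 3
Reactants: 4 2-[(2Z)-1-hydroxy-4-methylpent-2-en-3-yl]-5-methylphenol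
Product: 5 (2Z)-3-Ar-4-methylpent-2-en-1-ol
Conditions: NaH (1.0 equiv), THF, 0 °C; iPr3SiOSO2CF3, −78 → 0 °C
Reagents that add atoms: tri(propan-2-yl)silyl trifluoromethanesulfonate, CC(C)[Si](OS(=O)(=O)C(F)(F)F)(C(C)C)C(C)C
Why: O-Silylation of the sodium phenoxide, which forms selectively because the phenol is far more acidic than the alcohol, masks the phenol as the aryl silyl ether that later becomes the C6 silyl enol ether.

Step 4
Reactants: 5 (2Z)-3-Ar-4-methylpent-2-en-1-ol
Product: 6 [(2S,3R)-3-Ar-3-(propan-2-yl)oxiran-2-yl]methanol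
Conditions: Ti(OiPr)4 (10 mol %), L-(+)-diethyl tartrate (12 mol %), tBuOOH (decane), 4 Å molecular sieves, CH2Cl2, −25 °C
Reagents that add atoms: tert-butyl hydroperoxide, CC(C)(C)OO
Why: Sharpless asymmetric epoxidation: the titanium tartrate complex binds the allylic alcohol and the hydroperoxide and, with the L-(+)-tartrate, should deliver oxygen to the face that gives the (2S,3R)-epoxy alcohol (the sense found for Z-3,3-disubstituted allylic alcohols such as nerol), which sets the C4 carbinol centre and holds the aryl group and C2 cis on the oxirane.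

Step 5
Reactants: 6 [(2S,3R)-3-Ar-3-(propan-2-yl)oxiran-2-yl]methanol
Product: 8 sodium (2R,3R)-3-Ar-3-(propan-2-yl)oxirane-2-carboxylate, via epoxy aldehyde 7 (not isolated)
Conditions: TEMPO (10 mol %), NaOCl (5 mol %), NaClO2, MeCN/phosphate buffer (pH 6.8), rt; work-up at pH 8 (NaHCO3), isolated as the sodium salt
Reagents that add atoms: sodium chlorite, [Na+].[O-]Cl=O; sodium hydrogencarbonate (sodium counter-ion), [Na+].OC([O-])=O
Why: Oxoammonium oxidation to the aldehyde followed by chlorite oxidation to the carboxylate runs near neutral pH, and keeping the product as its salt avoids the acid-induced decarboxylative ring opening typical of aryl glycidic acids.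

Step 6
Reactants: 8 sodium (2R,3R)-3-Ar-3-(propan-2-yl)oxirane-2-carboxylate; 9 N-ethyl-N-nitrosourea
Product: 12 2-diazo-1-[(2R,3R)-3-Ar-3-(propan-2-yl)oxiran-2-yl]propan-1-one, via diazoethane 10 (not isolated), via mixed anhydride 11 (not isolated)
Conditions: 9, 40% aq. KOH, Et2O, 0 °C (ethereal 10 dried over KOH pellets); 8, iBuOCOCl, THF, −20 °C; then 10 (3 equiv), −20 → 0 °C
Reagents that add atoms: none
Why: Acylation of a diazoalkane by a mixed carbonic anhydride (the first stage of an Arndt–Eistert sequence) gives the α-diazo ketone without acid or strong base, so the epoxide survives, and diazoethane brings C1 together with its methyl group.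

Step 7
Reactants: 12 2-diazo-1-[(2R,3R)-3-Ar-3-(propan-2-yl)oxiran-2-yl]propan-1-one
Product: 14 3β,4β-epoxy-4α-isopropyl-1β,8-dimethyl-6-[tri(propan-2-yl)silyloxy]bicyclo[5.3.0]deca-5,7,9-trien-2-one, via norcaradiene 13 (not isolated)
Conditions: Rh2(OAc)4 (1 mol %), CH2Cl2, 40 °C, slow addition of 12 (high dilution)
Reagents that add atoms: none
Why: Rh2(OAc)4 turns the diazo ketone into an electrophilic acyl carbenoid at C1, which cyclopropanates the arene bond C5–C10 (ipso carbon and the unsubstituted ortho carbon) to norcaradiene 13, and 13 opens by disrotatory 6π electrocyclic cleavage of C5–C10 to the cycloheptatriene 14, a net insertion of C1 into the benzene ring (Buchner reaction). The closest known reaction type is the intramolecular Buchner cyclisation of 2-diazo-5-arylpentan-3-ones to 8a-methyl-3,4-dihydroazulen-1(2H)-ones, which tolerates the methyl group on the diazo carbon and a benzylic substituent; the epoxide in the tether is the new feature here. The five-membered ring (C1–C5) closes when the carbenoid, held by the two-atom tether C3–C4, adds to the ipso/ortho π-bond in a 5-exo sense, and the seven-membered ring (C1, C5–C10) arises by one-carbon expansion of the six-membered aromatic ring. The only new stereocentre that persists, C1, is set by C4: in the rotamer about C4–C5 that turns the isopropyl group away from the ortho silyloxy group the epoxide oxygen lies on the C6 side, so C10 adds to the face of the new cyclopentanone anti to the epoxide and the C1 methyl ends up cis to the C4 oxygen (1β-methyl, 4β-oxygen). The step needs attack at C5–C10 and not at C5–C6, which the bulky OSi(iPr)3 group on C6 secures, and capture of the carbenoid by the arene faster than 1,2-hydride shift from its methyl group or C–H insertion, which the cis-epoxide secures by holding the carbenoid over the electron-rich ring and the isopropyl C–H bonds out of reach.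

Step 8
Reactants: 14 3β,4β-epoxy-4α-isopropyl-1β,8-dimethyl-6-[tri(propan-2-yl)silyloxy]bicyclo[5.3.0]deca-5,7,9-trien-2-one
Product: 16 4β-hydroxy-4α-isopropyl-1β,8-dimethyl-6-[tri(propan-2-yl)silyloxy]bicyclo[5.3.0]deca-5,7,9-trien-2-one, via phenylselanyl ketone 15 (not isolated)
Conditions: (PhSe)2, NaBH4, EtOH, 0 °C; AcOH (1 equiv); then 14, 0 °C → rt
Reagents that add atoms: none
Why: Selenoborate reduction of an α,β-epoxy ketone: benzeneselenolate opens the oxirane by SN2 attack at C3 (α to the carbonyl, anti to the oxygen), a second selenolate removes selenium from 15 to give the enolate, and protonation leaves the C4–O bond and its configuration untouched, while the acetic acid buffer suppresses retro-aldol cleavage of the β-hydroxy ketone.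

Step 9
Reactants: 16 4β-hydroxy-4α-isopropyl-1β,8-dimethyl-6-[tri(propan-2-yl)silyloxy]bicyclo[5.3.0]deca-5,7,9-trien-2-one
Product: 17 4α-isopropyl-1β,8-dimethyl-6-[tri(propan-2-yl)silyloxy]bicyclo[5.3.0]deca-5,7,9-triene-2α,4β-diol
Conditions: Me4NBH(OAc)3 (5 equiv), MeCN/AcOH (4:1), −35 °C
Reagents that add atoms: none
Why: Evans–Saksena reduction: the β-face C4 hydroxyl exchanges onto boron and delivers hydride intramolecularly to the β-face of the C2 carbonyl, which should give the 2α-alcohol (trans to the C1 methyl, the opposite of simple steric control), and the weak acid at low temperature should leave the silyl enol ether and the tertiary allylic alcohol intact.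

Step 10
Reactants: 17 4α-isopropyl-1β,8-dimethyl-6-[tri(propan-2-yl)silyloxy]bicyclo[5.3.0]deca-5,7,9-triene-2α,4β-diol
Product: 18 2α,4β-dihydroxy-4α-isopropyl-1β,8-dimethyl-5αH-bicyclo[5.3.0]deca-7,9-dien-6-one
Conditions: Bu4NF (1.1 equiv), AcOH (1.5 equiv), THF, −40 → 0 °C
Reagents that add atoms: none
Why: Fluoride cleavage of the silyl enol ether and C-protonation of the enol at C5 (its only nucleophilic carbon) release the C6 ketone as a 2,4-dienone without strong acid, which avoids loss of the C4 hydroxyl by ionisation, and the trans-fused 5αH ketone is expected as the more stable epimer because C6 then lies next to the C4 hydroxyl (hydrogen bond to the carbonyl) and not next to the isopropyl group.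

Step 11
Reactants: 18 2α,4β-dihydroxy-4α-isopropyl-1β,8-dimethyl-5αH-bicyclo[5.3.0]deca-7,9-dien-6-one
Product: 19 9α,10α-epoxy-2α,4β-dihydroxy-4α-isopropyl-1β,8-dimethyl-5αH-bicyclo[5.3.0]dec-7-en-6-one
Conditions: mCPBA (1.1 equiv), NaHCO3, CH2Cl2, 0 °C
Reagents that add atoms: 3-chloroperoxybenzoic acid, O=C(OO)c1cccc(Cl)c1
Why: Prilezhaev epoxidation of a dienone takes place at the γ,δ-alkene (C9=C10), the more electron-rich one, and should come from the α-face, opposite the C1 methyl and guided by hydrogen bonding to the homoallylic 2α-hydroxyl, which sets C10 (and C9).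

Step 12
Reactants: 19 9α,10α-epoxy-2α,4β-dihydroxy-4α-isopropyl-1β,8-dimethyl-5αH-bicyclo[5.3.0]dec-7-en-6-one
Product: 20 2α,4β,10α-trihydroxy-4α-isopropyl-1β,8-dimethyl-5αH-bicyclo[5.3.0]dec-8-en-6-one
Conditions: SmI2 (2.2 equiv), THF/MeOH, −78 °C
Reagents that add atoms: none
Why: SmI2 reduction of a γ,δ-epoxy-α,β-unsaturated ketone: electron transfer to the enone cleaves the allylic C9–O bond to a samarium dienolate, whose kinetic protonation at C7 gives the β,γ-unsaturated ketone, so the C8=C9 alkene and the 10α-hydroxyl appear in one step with the C10–O bond untouched.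

Step 13
Reactants: 20 2α,4β,10α-trihydroxy-4α-isopropyl-1β,8-dimethyl-5αH-bicyclo[5.3.0]dec-8-en-6-one
Product: 21 2α,10α-diacetoxy-4β-hydroxy-4α-isopropyl-1β,8-dimethyl-5αH-bicyclo[5.3.0]dec-8-en-6-one
Conditions: Ac2O, pyridine, 4-(dimethylamino)pyridine (cat.), CH2Cl2, 0 °C → rt
Reagents that add atoms: acetic anhydride, CC(=O)OC(C)=O
Why: Nucleophile-catalysed acylation esterifies the two secondary hydroxyls (C2 and C10) while the tertiary C4 hydroxyl does not react, and the mild base at low temperature should not move the β,γ-alkene into conjugation.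

Step 14
Reactants: 21 2α,10α-diacetoxy-4β-hydroxy-4α-isopropyl-1β,8-dimethyl-5αH-bicyclo[5.3.0]dec-8-en-6-one
Product: 22 2α,10α-diacetoxy-4α-isopropyl-1β,8-dimethyl-5αH-bicyclo[5.3.0]dec-8-ene-4β,6α-diol
Conditions: Me4NBH(OAc)3 (5 equiv), MeCN/AcOH (4:1), −30 → −20 °C
Reagents that add atoms: none
Why: Evans–Saksena reduction, a second use of the C4 hydroxyl: C4–O sits on the β-face of the seven-membered ring next to C6, so internal hydride delivery should give the 6α-alcohol, and only the trans-fused C5 epimer can bring its carbonyl within reach of the boron hydride, which also fixes C5.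

Step 15
Reactants: 22 2α,10α-diacetoxy-4α-isopropyl-1β,8-dimethyl-5αH-bicyclo[5.3.0]dec-8-ene-4β,6α-diol
Product: 23 2α,10α-diacetoxy-8α,9α-epoxy-4α-isopropyl-1β,8β-dimethyl-5αH-bicyclo[5.3.0]decane-4β,6α-diol
Conditions: VO(acac)2 (5 mol %), tBuOOH (decane), CH2Cl2, 0 °C → rt
Reagents that add atoms: tert-butyl hydroperoxide, CC(C)(C)OO
Why: Hydroxyl-directed vanadium-catalysed epoxidation of a homoallylic alcohol: the vanadate ester of the 6α-hydroxyl should deliver oxygen to the α-face of the C8=C9 alkene, which sets C8 and C9 and never passes through a base-sensitive β,γ-epoxy ketone.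

Step 16
Reactants: 23 2α,10α-diacetoxy-8α,9α-epoxy-4α-isopropyl-1β,8β-dimethyl-5αH-bicyclo[5.3.0]decane-4β,6α-diol; 24 angelic acid [(2Z)-2-methylbut-2-enoic acid]
Product: 26 CNP0170993.1, via mixed anhydride 25 (not isolated)
Conditions: 24, 2,4,6-Cl3C6H2COCl, Et3N, toluene, rt; then 23, 75 °C
Reagents that add atoms: none
Why: Yamaguchi esterification through the 2,4,6-trichlorobenzoyl mixed anhydride, run without a nucleophilic catalyst, acylates the only secondary hydroxyl (C6) and should keep the Z geometry of the angelate, while the tertiary C4 hydroxyl stays free.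

**Compound list**

1 | 3-methylphenol (m-cresol) | Cc1cccc(O)c1 | starting material
2 | ethyl 4-methyl-3-oxopentanoate | CCOC(=O)CC(=O)C(C)C | starting material
3 | 7-methyl-4-(propan-2-yl)-2H-chromen-2-one | CC(C)C1=CC(=O)Oc2cc(C)ccc12 | intermediate
4 | 2-[(2Z)-1-hydroxy-4-methylpent-2-en-3-yl]-5-methylphenol | CC(C)/C(=C/CO)c1ccc(C)cc1O | intermediate
5 | (2Z)-3-Ar-4-methylpent-2-en-1-ol | CC(C)/C(=C/CO)c1ccc(C)cc1O[Si](C(C)C)(C(C)C)C(C)C | intermediate
6 | [(2S,3R)-3-Ar-3-(propan-2-yl)oxiran-2-yl]methanol | CC(C)[Si](C(C)C)(C(C)C)Oc1cc(C)ccc1[C@@]1(C(C)C)O[C@H]1CO | intermediate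
7 | (2R,3R)-3-Ar-3-(propan-2-yl)oxirane-2-carbaldehyde | CC(C)[Si](C(C)C)(C(C)C)Oc1cc(C)ccc1[C@@]1(C(C)C)O[C@H]1C=O | intermediate
8 | sodium (2R,3R)-3-Ar-3-(propan-2-yl)oxirane-2-carboxylate | CC(C)[Si](C(C)C)(C(C)C)Oc1cc(C)ccc1[C@@]1(C(C)C)O[C@H]1C(=O)[O-].[Na+] | intermediate
9 | N-ethyl-N-nitrosourea | CCN(N=O)C(N)=O | starting material
10 | diazoethane | CC=[N+]=[N-] | intermediate
11 | (2R,3R)-3-Ar-3-(propan-2-yl)oxirane-2-carboxylic 2-methylpropyl carbonic anhydride | CC(C)[Si](C(C)C)(C(C)C)Oc1cc(C)ccc1[C@@]1(C(C)C)O[C@H]1C(=O)OC(=O)OCC(C)C | intermediate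
12 | 2-diazo-1-[(2R,3R)-3-Ar-3-(propan-2-yl)oxiran-2-yl]propan-1-one | CC(C)[Si](C(C)C)(C(C)C)Oc1cc(C)ccc1[C@@]1(C(C)C)O[C@H]1C(=O)C(C)=[N+]=[N-] | intermediate
13 | norcaradiene valence tautomer of 14 (cyclopropane C1–C5–C10 on the α-face, C6=C7 and C8=C9 double bonds) | CC(C)[Si](C(C)C)(C(C)C)OC1=CC(C)=C[C@@H]2[C@@]3(C)C(=O)[C@@H]4O[C@]4(C(C)C)[C@@]123 | intermediate
14 | 3β,4β-epoxy-4α-isopropyl-1β,8-dimethyl-6-[tri(propan-2-yl)silyloxy]bicyclo[5.3.0]deca-5,7,9-trien-2-one | CC(C)[Si](C(C)C)(C(C)C)OC1=C2[C@@]3(C(C)C)O[C@H]3C(=O)[C@]2(C)C=CC(C)=C1 | intermediate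
15 | 4β-hydroxy-4α-isopropyl-1β,8-dimethyl-3α-(phenylselanyl)-6-[tri(propan-2-yl)silyloxy]bicyclo[5.3.0]deca-5,7,9-trien-2-one | CC(C)[Si](C(C)C)(C(C)C)OC1=C2[C@](O)(C(C)C)[C@H]([Se]c3ccccc3)C(=O)[C@]2(C)C=CC(C)=C1 | intermediate
16 | 4β-hydroxy-4α-isopropyl-1β,8-dimethyl-6-[tri(propan-2-yl)silyloxy]bicyclo[5.3.0]deca-5,7,9-trien-2-one | CC(C)[Si](C(C)C)(C(C)C)OC1=C2[C@](O)(C(C)C)CC(=O)[C@]2(C)C=CC(C)=C1 | intermediate
17 | 4α-isopropyl-1β,8-dimethyl-6-[tri(propan-2-yl)silyloxy]bicyclo[5.3.0]deca-5,7,9-triene-2α,4β-diol | CC(C)[Si](C(C)C)(C(C)C)OC1=C2[C@](O)(C(C)C)C[C@H](O)[C@]2(C)C=CC(C)=C1 | intermediate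
18 | 2α,4β-dihydroxy-4α-isopropyl-1β,8-dimethyl-5αH-bicyclo[5.3.0]deca-7,9-dien-6-one | O=C1C=C(C)C=C[C@@]2(C)[C@@H](O)C[C@@](O)(C(C)C)[C@H]12 | intermediate
19 | 9α,10α-epoxy-2α,4β-dihydroxy-4α-isopropyl-1β,8-dimethyl-5αH-bicyclo[5.3.0]dec-7-en-6-one | O=C1C=C(C)[C@H]3O[C@H]3[C@@]2(C)[C@@H](O)C[C@@](O)(C(C)C)[C@H]12 | intermediate
20 | 2α,4β,10α-trihydroxy-4α-isopropyl-1β,8-dimethyl-5αH-bicyclo[5.3.0]dec-8-en-6-one | O=C1CC(C)=C[C@@H](O)[C@@]2(C)[C@@H](O)C[C@@](O)(C(C)C)[C@H]12 | intermediate
21 | 2α,10α-diacetoxy-4β-hydroxy-4α-isopropyl-1β,8-dimethyl-5αH-bicyclo[5.3.0]dec-8-en-6-one | O=C1CC(C)=C[C@@H](OC(C)=O)[C@@]2(C)[C@@H](OC(C)=O)C[C@@](O)(C(C)C)[C@H]12 | intermediate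
22 | 2α,10α-diacetoxy-4α-isopropyl-1β,8-dimethyl-5αH-bicyclo[5.3.0]dec-8-ene-4β,6α-diol | O[C@H]1CC(C)=C[C@@H](OC(C)=O)[C@@]2(C)[C@@H](OC(C)=O)C[C@@](O)(C(C)C)[C@H]12 | intermediate
23 | 2α,10α-diacetoxy-8α,9α-epoxy-4α-isopropyl-1β,8β-dimethyl-5αH-bicyclo[5.3.0]decane-4β,6α-diol | O[C@H]1C[C@@]2(C)O[C@H]2[C@@H](OC(C)=O)[C@@]2(C)[C@@H](OC(C)=O)C[C@@](O)(C(C)C)[C@H]12 | intermediate
24 | angelic acid [(2Z)-2-methylbut-2-enoic acid] | C/C=C(/C)C(=O)O | starting material
25 | (2Z)-2-methylbut-2-enoic 2,4,6-trichlorobenzoic anhydride | C/C=C(/C)C(=O)OC(=O)c1c(Cl)cc(Cl)cc1Cl | intermediate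
26 | CNP0170993.1: 2α,10α-diacetoxy-6α-[(2Z)-2-methylbut-2-enoyloxy]-8α,9α-epoxy-4α-isopropyl-1β,8β-dimethyl-5αH-bicyclo[5.3.0]decan-4β-ol | C/C=C(/C)C(=O)O[C@H]1C[C@@]2(C)O[C@H]2[C@@H](OC(C)=O)[C@@]2(C)[C@@H](OC(C)=O)C[C@@](O)(C(C)C)[C@H]12 | target

Total steps: 16. Longest linear sequence: 16 steps (1 → 26).

**Steps most likely to fail**

1. Step 7 (key step). The carbenoid may be lost before it reaches the arene: 1,2-hydride shift from its methyl group would give an enone, and the metal may open the electron-rich benzylic epoxide. The epoxy trienol ether may also ionise at C4 on isolation. The fallback opens the epoxide before the carbene step and sets out from 6. NaAlH2(OCH2CH2OMe)2 in THF (hydride opening of the 2,3-epoxy alcohol at C3) would give (3R)-3-Ar-4-methylpentane-1,3-diol F1. TEMPO/NaClO2 oxidation of the primary alcohol would give (3R)-3-Ar-3-hydroxy-4-methylpentanoic acid F2. Me3SiCl and imidazole would give trimethylsilyl (3R)-3-Ar-4-methyl-3-(trimethylsilyloxy)pentanoate F3. (COCl)2 with catalytic DMF would convert the silyl ester into (3R)-3-Ar-4-methyl-3-(trimethylsilyloxy)pentanoyl chloride F4. Diazoethane 10 with Et3N would give (5R)-5-Ar-2-diazo-6-methyl-5-(trimethylsilyloxy)heptan-3-one F5. Rh2(O2CC3F7)4 in CH2Cl2, whose perfluorobutyrate ligands favour arene addition over insertion into the isopropyl C–H bond, would lead through the norcaradiene valence tautomer F6 to 4α-isopropyl-1β,8-dimethyl-6-[tri(propan-2-yl)silyloxy]-4β-(trimethylsilyloxy)bicyclo[5.3.0]deca-5,7,9-trien-2-one F7. The larger benzylic substituent (isopropyl) should end up trans to the C1 methyl, as in open-chain Buchner cyclisations with a benzylic substituent. Et3N·3HF in THF at 0 °C would remove the trimethylsilyl ether, and the route is rejoined at 16.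

2. Step 10. Protonation of the enol at C5 may come from the β-face and give the cis-fused ketone, or the enolate may expel the C4 hydroxyl. The fallback sets C5 under thermodynamic chelate control instead of by protonation and sets out from 17. The fluoride step would be run as before; the cis-fused ketone 2α,4β-dihydroxy-4α-isopropyl-1β,8-dimethyl-5βH-bicyclo[5.3.0]deca-7,9-dien-6-one F8 would then be treated with MgBr2·OEt2 and iPr2NEt in CH2Cl2 at 0 °C (soft enolisation). Only the trans-fused epimer can hold magnesium between the C4 hydroxyl and the C6 carbonyl oxygen, so the equilibrium should drain to 18, where the route is rejoined.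

3. Step 4. The bulky aryl group cis to the hydroxymethyl group may make the titanium-bound epoxidation slow and poorly face-selective, and the titanium alkoxide may open the electron-rich benzylic epoxide. The fallback replaces substrate binding by a reagent-controlled dioxirane and sets out from 5: Shi epoxidation with the L-fructose-derived ketone catalyst (the enantiomer of the usual D-fructose-derived one), KHSO5 (as its triple salt), K2CO3 buffer, MeCN/dimethoxymethane, 0 °C. By analogy with the (R,R)-epoxide that the D-fructose-derived ketone gives from 1-phenylcyclohexene, the enantiomeric ketone is the one expected to attack the face that leads to the (2S,3R)-epoxide. The medium is basic, the product is 6 itself, and no new compound is made.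

**Further compounds**

F1 | step 7 | (3R)-3-Ar-4-methylpentane-1,3-diol | CC(C)[Si](C(C)C)(C(C)C)Oc1cc(C)ccc1[C@](O)(C(C)C)CCO
F2 | step 7 | (3R)-3-Ar-3-hydroxy-4-methylpentanoic acid | CC(C)[Si](C(C)C)(C(C)C)Oc1cc(C)ccc1[C@](O)(C(C)C)CC(=O)O
F3 | step 7 | trimethylsilyl (3R)-3-Ar-4-methyl-3-(trimethylsilyloxy)pentanoate | CC(C)[Si](C(C)C)(C(C)C)Oc1cc(C)ccc1[C@](O[Si](C)(C)C)(C(C)C)CC(=O)O[Si](C)(C)C
F4 | step 7 | (3R)-3-Ar-4-methyl-3-(trimethylsilyloxy)pentanoyl chloride | CC(C)[Si](C(C)C)(C(C)C)Oc1cc(C)ccc1[C@](O[Si](C)(C)C)(C(C)C)CC(=O)Cl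
F5 | step 7 | (5R)-5-Ar-2-diazo-6-methyl-5-(trimethylsilyloxy)heptan-3-one | CC(C)[Si](C(C)C)(C(C)C)Oc1cc(C)ccc1[C@](O[Si](C)(C)C)(C(C)C)CC(=O)C(C)=[N+]=[N-]
F6 | step 7 | norcaradiene valence tautomer of F7 | CC(C)[Si](C(C)C)(C(C)C)OC1=CC(C)=C[C@@H]2[C@@]3(C)C(=O)C[C@@](O[Si](C)(C)C)(C(C)C)[C@@]123
F7 | step 7 | 4α-isopropyl-1β,8-dimethyl-6-[tri(propan-2-yl)silyloxy]-4β-(trimethylsilyloxy)bicyclo[5.3.0]deca-5,7,9-trien-2-one | CC(C)[Si](C(C)C)(C(C)C)OC1=C2[C@](O[Si](C)(C)C)(C(C)C)CC(=O)[C@]2(C)C=CC(C)=C1
F8 | step 10 | 2α,4β-dihydroxy-4α-isopropyl-1β,8-dimethyl-5βH-bicyclo[5.3.0]deca-7,9-dien-6-one | O=C1C=C(C)C=C[C@@]2(C)[C@@H](O)C[C@@](O)(C(C)C)[C@@H]12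
F0 | step 4 | none | none
A1 | direct plan | (3R,5S,6E)-3-ethynyl-2,6-dimethyl-7-[(1R,2R)-2-methylcyclopropyl]-3,5-bis(triethylsilyloxy)hept-6-ene | C#C[C@](O[Si](CC)(CC)CC)(C(C)C)C[C@H](O[Si](CC)(CC)CC)/C(C)=C/[C@@H]1C[C@H]1C
A2 | direct plan | 4α-isopropyl-1β,8α-dimethyl-2α,4β-bis(triethylsilyloxy)bicyclo[5.3.0]deca-5,9-diene | C1[C@@H](C)C=C[C@@]2(C)[C@@H](O[Si](CC)(CC)CC)C[C@@](O[Si](CC)(CC)CC)(C(C)C)C2=C1
A3 | direct plan | 2α,10α-diacetoxy-8α,9α-epoxy-4α-isopropyl-1β,8β-dimethyl-4β-(triethylsilyloxy)bicyclo[5.3.0]dec-5-ene | C1[C@@]3(C)O[C@H]3[C@@H](OC(C)=O)[C@@]2(C)[C@@H](OC(C)=O)C[C@@](O[Si](CC)(CC)CC)(C(C)C)C2=C1
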